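**Retrosynthetic overview**

1. Target 26 ⇐ tris(silyl ether) 25 (desilylation) ⇐ bis(tertiary boronic ester) 22 (double Zweifel vinylation, each C–B becoming C–CH=CH2 with retention).
2. 22 ⇐ bis(carbamate) 15 + two homogeranyl pinacol boronates 19. The strategy rests on the quaternary carbon C3 of each 3,7,11-trimethyldodeca-1,6,10-trien-3-yl chain: it is benzylic (bonded to ring A para to its OH, and to ring B para to the middle OH) and carries a methyl group, so it is a 1-arylethyl carbamate in disguise, and both C3–C4 bonds are made by lithiation–borylation.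
3. 15 ⇐ two antipodal ketone reductions separated in time: the ring B acetyl is present from the start, the ring A acetyl is unmasked late from an aryl bromide (13 ⇐ 11). The carbamates are installed only after all phenols are silylated, because a benzylic carbamate para to a free amine or phenol would be lost by 1,6-elimination.
4. Diaryl ether ⇐ SNAr of benzodioxole phenol 2 (from 1) with 4-bromo-2-fluoro-1-nitrobenzene 3, then nitro → OH through the aniline; 19 ⇐ geranyl bromide 16 (borylation, Matteson homologation).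
5. No ring is formed: both benzene rings are bought, and the only ring closed on the way is the temporary dioxole of 2.

Key step: step 14

Remark: ring A is the 4-hydroxy-3-aryloxyphenyl ring and ring B the 3-aryloxy-4,5-dihydroxyphenyl ring; TBS = tert-butyldimethylsilyl, Cb = N,N-diisopropylcarbamoyl, Bpin = 4,4,5,5-tetramethyl-1,3,2-dioxaborolan-2-yl.

**Route**

Step 1
Reactants: 1 1-(3,4,5-trihydroxyphenyl)ethanone
Product: 2 1-(7-hydroxy-2,2-diphenyl-1,3-benzodioxol-5-yl)ethanone
Conditions: Ph2CCl2 (1.2 equiv), Ph2O, 175 °C, N2 sweep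
Reagents that add atoms: dichlorodiphenylmethane, ClC(Cl)(c1ccccc1)c1ccccc1
Why: Thermal ketalisation; the symmetric triol can close a five-membered dioxole only across two adjacent hydroxyls, so either adjacent pair gives the same benzodioxole and leaves one flanking phenol free for the ether synthesis.

Step 2
Reactants: 2 1-(7-hydroxy-2,2-diphenyl-1,3-benzodioxol-5-yl)ethanone; 3 4-bromo-2-fluoro-1-nitrobenzene
Product: 4 1-[7-(5-bromo-2-nitrophenoxy)-2,2-diphenyl-1,3-benzodioxol-5-yl]ethanone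
Conditions: K2CO3, DMF, rt → 40 °C
Reagents that add atoms: none
Why: Nucleophilic aromatic substitution (SNAr); the phenoxide of 2 displaces the fluoride ortho to the nitro group through a Meisenheimer adduct, far faster than it could displace the bromide para to the nitro group.

Step 3
Reactants: 4 1-[7-(5-bromo-2-nitrophenoxy)-2,2-diphenyl-1,3-benzodioxol-5-yl]ethanone
Product: 5 1-[7-(2-amino-5-bromophenoxy)-2,2-diphenyl-1,3-benzodioxol-5-yl]ethanone
Conditions: Fe powder, NH4Cl, EtOH/H2O (4:1), 80 °C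
Reagents that add atoms: none
Why: Béchamp-type iron reduction of the nitro group, which leaves the aryl bromide, the aryl ketone and the ketal untouched.

Step 4
Reactants: 5 1-[7-(2-amino-5-bromophenoxy)-2,2-diphenyl-1,3-benzodioxol-5-yl]ethanone
Product: 7 1-[7-(5-bromo-2-hydroxyphenoxy)-2,2-diphenyl-1,3-benzodioxol-5-yl]ethanone, via arylboronic pinacol ester 6 (not isolated)
Conditions: t-BuONO, B2pin2, MeCN, rt; then 30% H2O2, 1 M NaOH, THF, 0 °C
Reagents that add atoms: hydrogen peroxide, OO (oxygen of the phenol); bis(pinacolato)diboron, CC1(C)OB(OC1(C)C)B1OC(C)(C)C(C)(C)O1 (boron of intermediate 6 only)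
Why: Sandmeyer-type borylation, in which the alkyl nitrite diazotises the aniline under neutral conditions and the aryl radical is captured by the diboron reagent, followed by peroxide oxidation of the C–B bond to the phenol with ketal, ketone and bromide intact.

Step 5
Reactants: 7 1-[7-(5-bromo-2-hydroxyphenoxy)-2,2-diphenyl-1,3-benzodioxol-5-yl]ethanone
Product: 8 1-[3-(5-bromo-2-hydroxyphenoxy)-4,5-dihydroxyphenyl]ethanone
Conditions: AcOH/H2O (4:1), 100 °C, N2
Reagents that add atoms: none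
Why: Acid hydrolysis of the diphenylmethylene ketal, run at this stage because the molecule still has no acid-sensitive benzylic ester or alkene.

Step 6
Reactants: 8 1-[3-(5-bromo-2-hydroxyphenoxy)-4,5-dihydroxyphenyl]ethanone
Product: 9 1-{3-[5-bromo-2-(TBSO)phenoxy]-4,5-bis(TBSO)phenyl}ethanone
Conditions: TBSCl (4.5 equiv), imidazole, DMF, rt → 40 °C
Reagents that add atoms: tert-butyldimethylsilyl chloride, CC(C)(C)[Si](C)(C)Cl
Why: Silylation of all three phenols, which caps the para oxygens of both rings before any benzylic leaving group is introduced.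

Step 7
Reactants: 9 1-{3-[5-bromo-2-(TBSO)phenoxy]-4,5-bis(TBSO)phenyl}ethanone
Product: 10 (1S)-1-{3-[5-bromo-2-(TBSO)phenoxy]-4,5-bis(TBSO)phenyl}ethanol
Conditions: (R)-2-methyl-CBS-oxazaborolidine (15 mol %), BH3·SMe2, THF, −20 °C; MeOH quench
Reagents that add atoms: none
Why: Corey–Bakshi–Shibata reduction; the (R)-oxazaborolidine places the aryl group away from its boron substituent and delivers hydride to the Re face of the aryl methyl ketone, setting the S carbinol of ring B.

Step 8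
Reactants: 10 (1S)-1-{3-[5-bromo-2-(TBSO)phenoxy]-4,5-bis(TBSO)phenyl}ethanol
Product: 11 (1S)-1-{3-[5-bromo-2-(TBSO)phenoxy]-4,5-bis(TBSO)phenyl}ethyl N,N-diisopropylcarbamate
Conditions: i-Pr2NCOCl, Et3N, DMAP (cat.), CH2Cl2, reflux
Reagents that add atoms: N,N-diisopropylcarbamoyl chloride, CC(C)N(C(C)C)C(Cl)=O
Why: O-Carbamoylation of the secondary benzylic alcohol; no bond to the stereocentre is touched, so the S configuration is kept.

Step 9
Reactants: 11 (1S)-1-{3-[5-bromo-2-(TBSO)phenoxy]-4,5-bis(TBSO)phenyl}ethyl N,N-diisopropylcarbamate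
Product: 13 (1S)-1-{3-[5-acetyl-2-(TBSO)phenoxy]-4,5-bis(TBSO)phenyl}ethyl N,N-diisopropylcarbamate, via 1-ethoxyvinyl arene 12 (not isolated)
Conditions: Bu3Sn[C(OEt)=CH2], PdCl2(PPh3)2 (5 mol %), toluene, 100 °C; then 1 M HCl, THF, 0 °C
Reagents that add atoms: tributyl(1-ethoxyvinyl)stannane, CCCC[Sn](CCCC)(CCCC)C(=C)OCC; water, O
Why: Stille coupling of the aryl bromide with the 1-ethoxyvinyl stannane and mild acid hydrolysis of the enol ether unveil the ring A acetyl group only now, so that it never coexists with the ring B ketone.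

Step 10
Reactants: 13 (1S)-1-{3-[5-acetyl-2-(TBSO)phenoxy]-4,5-bis(TBSO)phenyl}ethyl N,N-diisopropylcarbamate
Product: 14 (1S)-1-{3-[5-[(1R)-1-hydroxyethyl]-2-(TBSO)phenoxy]-4,5-bis(TBSO)phenyl}ethyl N,N-diisopropylcarbamate
Conditions: (S)-2-methyl-CBS-oxazaborolidine (15 mol %), BH3·SMe2, THF, −20 °C; MeOH quench
Reagents that add atoms: none
Why: Corey–Bakshi–Shibata reduction with the antipodal (S)-oxazaborolidine delivers hydride to the Si face and sets the R carbinol of ring A, the ring B carbamate being inert to borane at this temperature.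

Step 11
Reactants: 14 (1S)-1-{3-[5-[(1R)-1-hydroxyethyl]-2-(TBSO)phenoxy]-4,5-bis(TBSO)phenyl}ethyl N,N-diisopropylcarbamate
Product: 15 (1S)-1-{3-[5-[(1R)-1-(N,N-diisopropylcarbamoyloxy)ethyl]-2-(TBSO)phenoxy]-4,5-bis(TBSO)phenyl}ethyl N,N-diisopropylcarbamate (bis(carbamate), R on ring A, S on ring B)
Conditions: i-Pr2NCOCl, Et3N, DMAP (cat.), CH2Cl2, reflux
Reagents that add atoms: N,N-diisopropylcarbamoyl chloride, CC(C)N(C(C)C)C(Cl)=O
Why: Second O-carbamoylation with retention completes the bis(carbamate), in which both carbamates sit para to silyl ethers and are therefore not prone to 1,6-elimination.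

Step 12 (boronate branch)
Reactants: 16 geranyl bromide, (2E)-1-bromo-3,7-dimethylocta-2,6-diene
Product: 17 2-[(2E)-3,7-dimethylocta-2,6-dien-1-yl]-4,4,5,5-tetramethyl-1,3,2-dioxaborolane (geranyl Bpin)
Conditions: B2pin2, Pd2(dba)3 (1 mol %), THF, 60 °C
Reagents that add atoms: bis(pinacolato)diboron, CC1(C)OB(OC1(C)C)B1OC(C)(C)C(C)(C)O1
Why: Palladium-catalysed borylation of the allylic bromide through a π-allyl palladium intermediate, which should give the linear E allylic boronate.

Step 13 (boronate branch)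
Reactants: 17 geranyl Bpin
Product: 19 2-[(3E)-4,8-dimethylnona-3,7-dien-1-yl]-4,4,5,5-tetramethyl-1,3,2-dioxaborolane (homogeranyl Bpin), via chloromethyl boronate complex 18 (not isolated)
Conditions: BrCH2Cl, n-BuLi, THF, −78 °C → rt
Reagents that add atoms: bromochloromethane, ClCBr; n-butyllithium, CCCC[Li] (lithium of intermediate 18 only)
Why: Matteson homologation; (chloromethyl)lithium adds to boron and the geranyl CH2 undergoes a 1,2-shift with loss of chloride, inserting one CH2 without touching the E alkene.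

Step 14
Reactants: 15 bis(carbamate) (R on ring A, S on ring B); 19 homogeranyl Bpin (3 equiv)
Product: 22 bis(tertiary pinacol boronic ester) in which ring A carries (2R,5E)-6,10-dimethyl-2-(Bpin)undeca-5,9-dien-2-yl and ring B the (2S,5E) counterpart, phenols as TBS ethers, via dilithiated biscarbamate 20 (not isolated), via bis(boronate) complex 21 (not isolated)
Conditions: s-BuLi (2.6 equiv), Et2O, −78 °C; 19, −78 °C; MgBr2 (1 M in MeOH), −78 °C → rt
Reagents that add atoms: sec-butyllithium, CCC(C)[Li] (lithium of intermediates 20 and 21 only)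
Why: Each carbamate carbonyl binds s-BuLi and directs removal of the adjacent benzylic hydrogen with retention, giving the configurationally stable dilithio species 20; boronate 19 captures each C–Li bond with retention to form complex 21, and on warming the homogeranyl CH2 shifts from boron to carbon anti to the departing carbamate (inversion), creating both C3–C4 bonds. This is the lithiation–borylation of enantioenriched secondary benzylic carbamates (a carbamate-directed lithiation followed by a Matteson-type 1,2-metallate rearrangement), applied twice in one molecule; no ring is closed. The two new quaternary stereocentres are controlled only by the carbinol configurations of 15, which the retention–inversion sequence converts into the R boronate on ring A and the S boronate on ring B. The step needs benzylic deprotonation to win over ortho-metalation and attack at silicon, which the proximity of the coordinating carbamate and the low temperature secure. It also needs migration to outrun dissociation of the electron-rich boronate complexes, which MgBr2 in MeOH secures by activating the carbamate leaving group and protonating any released carbanion.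

Step 15
Reactants: 22 bis(tertiary pinacol boronic ester)
Product: 25 tris(TBS) ether of the target, in which ring A carries (3R,6E)-3,7,11-trimethyldodeca-1,6,10-trien-3-yl and ring B the (3S,6E) chain, via bis(vinylboronate) complex 23 (not isolated), via bis(iodoalkyl boronate) 24 (not isolated)
Conditions: vinyllithium (6 equiv), THF, −78 → 0 °C; I2 (6 equiv), THF/MeOH, −78 °C; NaOMe (12 equiv), MeOH, −78 → 0 °C; aq Na2S2O3 at 0 °C
Reagents that add atoms: vinyllithium, [Li]C=C; iodine, II (iodine of intermediate 24 only)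
Why: Zweifel olefination; each boronate adds vinyllithium, iodine activates the vinyl group and triggers 1,2-migration of the tertiary carbon with retention, and methoxide induces anti elimination of boron and iodide to leave a vinyl group on each quaternary carbon.

Step 16
Reactants: 25 tris(TBS) ether of the target
Product: 26 3-{2-hydroxy-5-[(3R,6E)-3,7,11-trimethyldodeca-1,6,10-trien-3-yl]phenoxy}-5-[(3S,6E)-3,7,11-trimethyldodeca-1,6,10-trien-3-yl]benzene-1,2-diol (target)
Conditions: Bu4NF/AcOH (1:1, 4 equiv), THF, 0 °C → rt, degassed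
Reagents that add atoms: none
Why: Fluoride cleavage of the three aryl silyl ethers, buffered with acetic acid so that the catechol is not exposed as an air-sensitive phenoxide.

**Compound list**

1 | 1-(3,4,5-trihydroxyphenyl)ethanone | CC(=O)c1cc(O)c(O)c(O)c1 | starting material
2 | 1-(7-hydroxy-2,2-diphenyl-1,3-benzodioxol-5-yl)ethanone | CC(=O)c1cc(O)c2OC(c3ccccc3)(c3ccccc3)Oc2c1 | intermediate
3 | 4-bromo-2-fluoro-1-nitrobenzene | O=[N+]([O-])c1ccc(Br)cc1F | starting material
4 | 1-[7-(5-bromo-2-nitrophenoxy)-2,2-diphenyl-1,3-benzodioxol-5-yl]ethanone | CC(=O)c1cc(Oc2cc(Br)ccc2[N+](=O)[O-])c2OC(c3ccccc3)(c3ccccc3)Oc2c1 | intermediate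
5 | 1-[7-(2-amino-5-bromophenoxy)-2,2-diphenyl-1,3-benzodioxol-5-yl]ethanone | CC(=O)c1cc(Oc2cc(Br)ccc2N)c2OC(c3ccccc3)(c3ccccc3)Oc2c1 | intermediate
6 | 1-{7-[5-bromo-2-(Bpin)phenoxy]-2,2-diphenyl-1,3-benzodioxol-5-yl}ethanone | CC(=O)c1cc(Oc2cc(Br)ccc2B4OC(C)(C)C(C)(C)O4)c2OC(c3ccccc3)(c3ccccc3)Oc2c1 | intermediate (not isolated)
7 | 1-[7-(5-bromo-2-hydroxyphenoxy)-2,2-diphenyl-1,3-benzodioxol-5-yl]ethanone | CC(=O)c1cc(Oc2cc(Br)ccc2O)c2OC(c3ccccc3)(c3ccccc3)Oc2c1 | intermediate
8 | 1-[3-(5-bromo-2-hydroxyphenoxy)-4,5-dihydroxyphenyl]ethanone | CC(=O)c1cc(O)c(O)c(Oc2cc(Br)ccc2O)c1 | intermediate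
9 | 1-{3-[5-bromo-2-(TBSO)phenoxy]-4,5-bis(TBSO)phenyl}ethanone | CC(=O)c1cc(O[Si](C)(C)C(C)(C)C)c(O[Si](C)(C)C(C)(C)C)c(Oc2cc(Br)ccc2O[Si](C)(C)C(C)(C)C)c1 | intermediate
10 | (1S)-1-{3-[5-bromo-2-(TBSO)phenoxy]-4,5-bis(TBSO)phenyl}ethanol | C[C@H](O)c1cc(O[Si](C)(C)C(C)(C)C)c(O[Si](C)(C)C(C)(C)C)c(Oc2cc(Br)ccc2O[Si](C)(C)C(C)(C)C)c1 | intermediate
11 | (1S)-1-{3-[5-bromo-2-(TBSO)phenoxy]-4,5-bis(TBSO)phenyl}ethyl N,N-diisopropylcarbamate | C[C@H](OC(=O)N(C(C)C)C(C)C)c1cc(O[Si](C)(C)C(C)(C)C)c(O[Si](C)(C)C(C)(C)C)c(Oc2cc(Br)ccc2O[Si](C)(C)C(C)(C)C)c1 | intermediate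
12 | (1S)-1-{3-[5-(1-ethoxyvinyl)-2-(TBSO)phenoxy]-4,5-bis(TBSO)phenyl}ethyl N,N-diisopropylcarbamate | C[C@H](OC(=O)N(C(C)C)C(C)C)c1cc(O[Si](C)(C)C(C)(C)C)c(O[Si](C)(C)C(C)(C)C)c(Oc2cc(C(=C)OCC)ccc2O[Si](C)(C)C(C)(C)C)c1 | intermediate (not isolated)
13 | (1S)-1-{3-[5-acetyl-2-(TBSO)phenoxy]-4,5-bis(TBSO)phenyl}ethyl N,N-diisopropylcarbamate | C[C@H](OC(=O)N(C(C)C)C(C)C)c1cc(O[Si](C)(C)C(C)(C)C)c(O[Si](C)(C)C(C)(C)C)c(Oc2cc(C(C)=O)ccc2O[Si](C)(C)C(C)(C)C)c1 | intermediate
14 | (1S)-1-{3-[5-[(1R)-1-hydroxyethyl]-2-(TBSO)phenoxy]-4,5-bis(TBSO)phenyl}ethyl N,N-diisopropylcarbamate | C[C@@H](O)c1ccc(O[Si](C)(C)C(C)(C)C)c(Oc2cc([C@H](C)OC(=O)N(C(C)C)C(C)C)cc(O[Si](C)(C)C(C)(C)C)c2O[Si](C)(C)C(C)(C)C)c1 | intermediate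
15 | bis(N,N-diisopropylcarbamate), (1R)-carbinol on ring A and (1S)-carbinol on ring B, three phenols as TBS ethers | C[C@@H](OC(=O)N(C(C)C)C(C)C)c1ccc(O[Si](C)(C)C(C)(C)C)c(Oc2cc([C@H](C)OC(=O)N(C(C)C)C(C)C)cc(O[Si](C)(C)C(C)(C)C)c2O[Si](C)(C)C(C)(C)C)c1 | intermediate (key-step precursor)
16 | geranyl bromide, (2E)-1-bromo-3,7-dimethylocta-2,6-diene | CC(C)=CCC/C(C)=C/CBr | starting material
17 | 2-[(2E)-3,7-dimethylocta-2,6-dien-1-yl]-4,4,5,5-tetramethyl-1,3,2-dioxaborolane | CC(C)=CCC/C(C)=C/CB1OC(C)(C)C(C)(C)O1 | intermediate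
18 | lithium (chloromethyl)(geranyl)pinacolatoborate | [Li+].CC(C)=CCC/C(C)=C/C[B-]1(CCl)OC(C)(C)C(C)(C)O1 | intermediate (not isolated)
19 | 2-[(3E)-4,8-dimethylnona-3,7-dien-1-yl]-4,4,5,5-tetramethyl-1,3,2-dioxaborolane | CC(C)=CCC/C(C)=C/CCB1OC(C)(C)C(C)(C)O1 | intermediate
20 | dilithiated bis(carbamate), lithium in place of each benzylic hydrogen of 15 with retention | C[C@@]([Li])(OC(=O)N(C(C)C)C(C)C)c1ccc(O[Si](C)(C)C(C)(C)C)c(Oc2cc([C@]([Li])(C)OC(=O)N(C(C)C)C(C)C)cc(O[Si](C)(C)C(C)(C)C)c2O[Si](C)(C)C(C)(C)C)c1 | intermediate (not isolated)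
21 | dilithium bis(boronate) complex, each benzylic carbon bonded to a homogeranyl(pinacolato)borate and still carrying its carbamate | [Li+].[Li+].C[C@@]([B-]3(CC/C=C(\C)CCC=C(C)C)OC(C)(C)C(C)(C)O3)(OC(=O)N(C(C)C)C(C)C)c1ccc(O[Si](C)(C)C(C)(C)C)c(Oc2cc([C@]([B-]4(CC/C=C(\C)CCC=C(C)C)OC(C)(C)C(C)(C)O4)(C)OC(=O)N(C(C)C)C(C)C)cc(O[Si](C)(C)C(C)(C)C)c2O[Si](C)(C)C(C)(C)C)c1 | intermediate (not isolated)
22 | bis(tertiary pinacol boronic ester), (2R,5E)-6,10-dimethyl-2-(Bpin)undeca-5,9-dien-2-yl on ring A and the (2S,5E) group on ring B, phenols as TBS ethers | CC1(C)OB(OC1(C)C)[C@@](C)(CC/C=C(\C)CCC=C(C)C)c1ccc(O[Si](C)(C)C(C)(C)C)c(Oc2cc([C@](C)(B3OC(C)(C)C(C)(C)O3)CC/C=C(\C)CCC=C(C)C)cc(O[Si](C)(C)C(C)(C)C)c2O[Si](C)(C)C(C)(C)C)c1 | intermediate (key-step product)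
23 | dilithium bis(vinylboronate) complex of 22 | [Li+].[Li+].C=C[B-]3(OC(C)(C)C(C)(C)O3)[C@@](C)(CC/C=C(\C)CCC=C(C)C)c1ccc(O[Si](C)(C)C(C)(C)C)c(Oc2cc([C@](C)([B-]4(C=C)OC(C)(C)C(C)(C)O4)CC/C=C(\C)CCC=C(C)C)cc(O[Si](C)(C)C(C)(C)C)c2O[Si](C)(C)C(C)(C)C)c1 | intermediate (not isolated)
24 | bis(2-iodo-1-(Bpin)ethyl) compound, each quaternary carbon bonded to CH(Bpin)CH2I (configuration at CH(Bpin) not defined) | ICC(B3OC(C)(C)C(C)(C)O3)[C@@](C)(CC/C=C(\C)CCC=C(C)C)c1ccc(O[Si](C)(C)C(C)(C)C)c(Oc2cc([C@](C)(C(CI)B4OC(C)(C)C(C)(C)O4)CC/C=C(\C)CCC=C(C)C)cc(O[Si](C)(C)C(C)(C)C)c2O[Si](C)(C)C(C)(C)C)c1 | intermediate (not isolated)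
25 | tris(TBS) ether of the target, (3R,6E)-3,7,11-trimethyldodeca-1,6,10-trien-3-yl on ring A and the (3S,6E) chain on ring B | C=C[C@@](C)(CC/C=C(\C)CCC=C(C)C)c1ccc(O[Si](C)(C)C(C)(C)C)c(Oc2cc([C@](C)(C=C)CC/C=C(\C)CCC=C(C)C)cc(O[Si](C)(C)C(C)(C)C)c2O[Si](C)(C)C(C)(C)C)c1 | intermediate
26 | 3-{2-hydroxy-5-[(3R,6E)-3,7,11-trimethyldodeca-1,6,10-trien-3-yl]phenoxy}-5-[(3S,6E)-3,7,11-trimethyldodeca-1,6,10-trien-3-yl]benzene-1,2-diol | C=C[C@@](C)(CC/C=C(\C)CCC=C(C)C)c1ccc(O)c(Oc2cc([C@](C)(C=C)CC/C=C(\C)CCC=C(C)C)cc(O)c2O)c1 | target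

**Step count**

Total: 16 steps. Longest linear sequence: 14 steps (steps 1–11, 14, 15, 16); steps 12 and 13 form the boronate branch.

**Steps most likely to fail**

1. Step 14. The second benzylic lithiation may remain incomplete, and the electron-rich boronate complexes may dissociate back to boronate and carbanion before the 1,2-shift; either would leave mono-homologated material and erode the configuration at the quaternary carbons. The fallback changes the boron partner to the less hindered neopentyl glycol ester, whose complexes form essentially irreversibly at −78 °C and rearrange on warming without a Lewis acid. It sets out from 19 and 15 and comes back at 22. Boronate 19 would be cleaved with NaIO4 and NH4OAc in acetone/water to [(3E)-4,8-dimethylnona-3,7-dien-1-yl]boronic acid F1, which condensation with 2,2-dimethylpropane-1,3-diol (MgSO4, Et2O) should convert into homogeranyl neopentyl glycol boronate F2. Dilithiated 15 (s-BuLi, Et2O, −78 °C) would be trapped with F2 and warmed to give the bis(tertiary neopentyl glycol boronate) F3. Exchange of F3 with pinacol (Et2O, rt) should return the route to 22.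

2. Step 15. Complexation of the two hindered tertiary boronates by vinyllithium may be slow, and methoxide may remove aryl silyl groups while iodine is still present, which would open the way to iodination of the electron-rich rings. The fallback builds each vinyl group through a one-carbon homologation and a Wittig reaction, without iodine. It sets out from 22 and comes back at 25. Treatment of 22 with dichloromethyllithium (CH2Cl2, n-BuLi, THF, −100 °C → rt) should insert CHCl into each C–B bond with retention, giving the bis(α-chloroalkyl pinacol boronate) F4. Oxidation with NaBO3·4H2O in THF/H2O should convert F4 into the bis(aldehyde) F5, whose α-carbons are quaternary and cannot epimerise. Methylenation of F5 with Ph3P=CH2 (Ph3PCH3Br, KHMDS, THF, 0 °C) should give 25.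

3. Step 4. Hydrodediazoniation and other radical side reactions of the ortho-aryloxy aryl radical may compete with its capture by boron. The fallback avoids the aniline altogether by using an aldehyde as the activating group and a Dakin-type oxidation. It sets out from 2 and comes back at 7. Phenol 2 would displace fluoride from 4-bromo-2-fluorobenzaldehyde (K2CO3, DMF, 80 °C) to give 1-[7-(5-bromo-2-formylphenoxy)-2,2-diphenyl-1,3-benzodioxol-5-yl]ethanone F6. mCPBA in CH2Cl2 at 0 °C should oxidise the electron-rich aldehyde faster than the aryl methyl ketone and give the aryl formate F7. Methanolysis of F7 (K2CO3, MeOH, 0 °C) should give 7.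

**Further compounds**

F1 | step 14 | [(3E)-4,8-dimethylnona-3,7-dien-1-yl]boronic acid | CC(C)=CCC/C(C)=C/CCB(O)O
F2 | step 14 | 2-[(3E)-4,8-dimethylnona-3,7-dien-1-yl]-5,5-dimethyl-1,3,2-dioxaborinane | CC(C)=CCC/C(C)=C/CCB1OCC(C)(C)CO1
F3 | step 14 | bis(tertiary neopentyl glycol boronate), the 5,5-dimethyl-1,3,2-dioxaborinan-2-yl analogue of 22 with the same configuration at both quaternary carbons | CC1(C)COB(OC1)[C@@](C)(CC/C=C(\C)CCC=C(C)C)c1ccc(O[Si](C)(C)C(C)(C)C)c(Oc2cc([C@](C)(B3OCC(C)(C)CO3)CC/C=C(\C)CCC=C(C)C)cc(O[Si](C)(C)C(C)(C)C)c2O[Si](C)(C)C(C)(C)C)c1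
F4 | step 15 | bis(α-chloroalkyl pinacol boronate), each quaternary carbon of 22 bonded to CHCl(Bpin) with retention (configuration at CHCl not defined) | ClC(B3OC(C)(C)C(C)(C)O3)[C@@](C)(CC/C=C(\C)CCC=C(C)C)c1ccc(O[Si](C)(C)C(C)(C)C)c(Oc2cc([C@](C)(C(Cl)B4OC(C)(C)C(C)(C)O4)CC/C=C(\C)CCC=C(C)C)cc(O[Si](C)(C)C(C)(C)C)c2O[Si](C)(C)C(C)(C)C)c1
F5 | step 15 | bis(aldehyde), each quaternary carbon bonded to CHO, phenols as TBS ethers | O=C[C@@](C)(CC/C=C(\C)CCC=C(C)C)c1ccc(O[Si](C)(C)C(C)(C)C)c(Oc2cc([C@](C)(C=O)CC/C=C(\C)CCC=C(C)C)cc(O[Si](C)(C)C(C)(C)C)c2O[Si](C)(C)C(C)(C)C)c1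
F6 | step 4 | 1-[7-(5-bromo-2-formylphenoxy)-2,2-diphenyl-1,3-benzodioxol-5-yl]ethanone | CC(=O)c1cc(Oc2cc(Br)ccc2C=O)c2OC(c3ccccc3)(c3ccccc3)Oc2c1
F7 | step 4 | 1-[7-(5-bromo-2-formyloxyphenoxy)-2,2-diphenyl-1,3-benzodioxol-5-yl]ethanone | CC(=O)c1cc(Oc2cc(Br)ccc2OC=O)c2OC(c3ccccc3)(c3ccccc3)Oc2c1
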